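## Retrosynthetic overview

1. The 3β‑OH comes from a C3 ketone; the C4 gem‑dimethyl and 5α‑H come from reductive methylation of a 4‑methyl‑Δ4‑3‑ketone, itself from a cross‑conjugated dienone.
2. Key step: a 3‑alkyl‑2,4‑dimethylphenol (ring A as an arene) is oxidatively dearomatized at its para carbon; the tethered E‑olefin closes ring B (C9–C10) and water caps C8, setting C8, C9 and C10 together.
3. The phenol comes from an aryl bromide and a C21 pentaene by hydroboration/B‑alkyl Suzuki coupling (C5–C6).
4. The pentaene comes from farnesyl chloride and a C6 dienyl chloride by tail‑to‑tail allyl–allyl coupling (C11–C12).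
5. Ring order: A (pre‑formed, aromatic) → B (key step) → ring A reduced to the saturated oxidation level.

Assumptions: compounds 1, 3 and 6 are taken as commercial; 2 and 4 are made rather than bought. Terpenoid numbering is used in the text (C3 carbinol, C4 gem‑dimethyl, C5/C10 ring fusion, C8 tertiary carbinol, C9 side‑chain carbon, C11/C12 the first two side‑chain CH2 groups).

## Route

**Step 1**
Reactants: 1, 2‑bromo‑1,3‑dimethylbenzene
Product: 2, 3‑bromo‑2,4‑dimethylphenol
Conditions: phthaloyl peroxide (1.3 equiv), HFIP, 23 °C; then NaHCO3, MeOH/H2O, 50 °C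
Reagents that add atoms: phthaloyl peroxide, O=C1OOC(=O)c2ccccc12 (one O)
Why: electrophilic arene C–H hydroxylation with a diacyl peroxide; attack goes to the only ring position that is ortho/para to both methyls, and the aryl phthalate half‑ester prevents over‑oxidation until hydrolysis; no stereocenter.

**Step 2**
Reactants: 3, (2E)‑3‑methylpent‑2‑en‑4‑yn‑1‑ol
Product: 4, (2E)‑3‑methylpenta‑2,4‑dien‑1‑ol
Conditions: H2 (1 atm, 1.0 equiv uptake), Lindlar catalyst, quinoline, EtOAc, 0 °C → rt
Reagents that add atoms: none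
Why: Lindlar semi‑hydrogenation of the terminal alkyne to a vinyl group; the trisubstituted olefin is untouched and keeps its E geometry.

**Step 3**
Reactants: 4, (2E)‑3‑methylpenta‑2,4‑dien‑1‑ol
Product: 5, (3E)‑5‑chloro‑3‑methylpenta‑1,3‑diene (used at once as a cold solution)
Conditions: NCS, Me2S, CH2Cl2, −20 → 0 °C
Reagents that add atoms: N‑chlorosuccinimide, O=C1CCC(=O)N1Cl (Cl)
Why: Corey–Kim allylic chlorination, SN2 on the alkoxysulfonium salt without allylic transposition, so the E olefin is retained.

**Step 4**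
Reactants: 6, (2E,6E)‑farnesyl chloride; 5, (3E)‑5‑chloro‑3‑methylpenta‑1,3‑diene
Product: 7, (3E,7E,11E)‑3,8,12,16‑tetramethylheptadeca‑1,3,7,11,15‑pentaene
Conditions: Ba* (BaI2, Li biphenylide, THF); 6, −78 °C; then 5, −78 °C
Reagents that add atoms: none
Why: Yamamoto allylbarium allyl–allyl cross‑coupling; the farnesylbarium is configurationally stable at −78 °C and reacts α,α′ (SN2 at the primary allylic chloride), giving the tail‑to‑tail C11–C12 bond with all E olefins retained.

**Step 5**
Reactants: 7, the pentaene; 2, 3‑bromo‑2,4‑dimethylphenol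
Product: 8, 2,4‑dimethyl‑3‑[(3E,7E,11E)‑3,8,12,16‑tetramethylheptadeca‑3,7,11,15‑tetraen‑1‑yl]phenol
Conditions: 9‑BBN (1.05 equiv), THF, 0 °C → rt; then 2, Pd(OAc)2/SPhos, aq K3PO4, THF, 65 °C
Reagents that add atoms: none
Why: 9‑BBN hydroborates only the monosubstituted vinyl terminus (anti‑Markovnikov; trisubstituted olefins are inert), and B‑alkyl Suzuki–Miyaura coupling with a bulky biarylphosphine joins the di‑ortho‑substituted aryl bromide; the free phenoxide is tolerated.

**Step 6 (key step)**
Reactants: 8, the phenol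
Product: 9, (4aR,5R,6R)‑6‑hydroxy‑1,4a,6‑trimethyl‑5‑[(3E,7E)‑4,8,12‑trimethyltrideca‑3,7,11‑trien‑1‑yl]‑5,6,7,8‑tetrahydronaphthalen‑2(4aH)‑one (terpenoid numbering 8R,9R,10R; 10β‑Me, 9α‑H, 8α‑OH)
Conditions: preformed chiral C2‑symmetric aryl‑λ3‑iodane diacetate (Ishihara‑type bis‑lactamide, 1.2 equiv), NaHCO3, HFIP/CH2Cl2/H2O, −30 °C
Reagents that add atoms: water, O
Why: Proposed new method: the phenol exchanges onto the chiral I(III) centre, making the methyl‑bearing para carbon (C10) electrophilic; the tethered E‑trisubstituted olefin attacks through C9 in a six‑membered chair (Markovnikov) while water traps the developing tertiary C8 cation anti to the new C9–C10 bond, so 10‑Me/9‑H are trans and the 8‑OH is equatorial (α) with 8‑Me axial (β); the arene face, and hence absolute configuration, is selected by the iodane (the antipode giving the 8R,9R,10R series is fixed in a small screen; both are available from (R)‑ or (S)‑lactate); closest known chemistry is hypervalent‑iodine para‑dearomatization of phenols by tethered π‑nucleophiles (oxidative Prins/Friedel–Crafts‑type carbocyclization) and chiral aryl‑iodine(III) enantioselective phenol dearomatization, merged with a water‑terminated cation–olefin cyclization.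

**Step 7**
Reactants: 9, the dienone
Product: 10, (4aR,5R,6R)‑6‑hydroxy‑1,4a,6‑trimethyl‑5‑[(3E,7E)‑4,8,12‑trimethyltrideca‑3,7,11‑trien‑1‑yl]‑4,4a,5,6,7,8‑hexahydronaphthalen‑2(3H)‑one
Conditions: RhCl(PPh3)3 (5 mol%), H2 (1 atm), benzene/EtOH, rt
Reagents that add atoms: none
Why: Wilkinson hydrogenation reduces only the cis‑disubstituted C1=C2 enone olefin (the steroid 1,4‑dien‑3‑one → 4‑en‑3‑one precedent); the tetrasubstituted C4=C5 and the trisubstituted chain olefins are too hindered; no stereocenter changes.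

**Step 8**
Reactants: 10, the enone
Product: 11, (4aS,5R,6R,8aR)‑6‑hydroxy‑1,1,4a,6‑tetramethyl‑5‑[(3E,7E)‑4,8,12‑trimethyltrideca‑3,7,11‑trien‑1‑yl]octahydronaphthalen‑2(1H)‑one
Conditions: Li, NH3/THF, t‑BuOH (1 equiv), −78 °C; isoprene; then MeI, −78 → −33 °C
Reagents that add atoms: iodomethane, CI (CH3)
Why: Stork reductive alkylation; dissolving‑metal reduction protonates C5 axially to give the trans ring fusion (5α‑H, anti to the 10β‑Me), and the regiospecific C3–C4 enolate is C‑methylated to the gem‑dimethyl; isolated olefins and the tertiary alkoxide are unaffected.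

**Step 9**
Reactants: 11, the ketone
Product: 12, (2S,4aS,5R,6R,8aR)‑1,1,4a,6‑tetramethyl‑5‑[(3E,7E)‑4,8,12‑trimethyltrideca‑3,7,11‑trien‑1‑yl]decahydronaphthalene‑2,6‑diol (target)
Conditions: NaBH4, MeOH, 0 °C
Reagents that add atoms: none
Why: hydride reduction of the 4,4‑dimethyl‑3‑ketone by axial attack gives the equatorial 3β‑alcohol (3S), the usual outcome for 3‑oxo‑4,4‑dimethyl terpenoids.

## Compound list

1 | 2‑bromo‑1,3‑dimethylbenzene | Cc1cccc(C)c1Br | starting material
2 | 3‑bromo‑2,4‑dimethylphenol | Cc1ccc(O)c(C)c1Br | intermediate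
3 | (2E)‑3‑methylpent‑2‑en‑4‑yn‑1‑ol | C#C/C(C)=C/CO | starting material
4 | (2E)‑3‑methylpenta‑2,4‑dien‑1‑ol | C=C/C(C)=C/CO | intermediate
5 | (3E)‑5‑chloro‑3‑methylpenta‑1,3‑diene | C=C/C(C)=C/CCl | intermediate
6 | (2E,6E)‑farnesyl chloride | CC(C)=CCC/C(C)=C/CC/C(C)=C/CCl | starting material
7 | (3E,7E,11E)‑3,8,12,16‑tetramethylheptadeca‑1,3,7,11,15‑pentaene | C=C/C(C)=C/CC/C=C(C)/CC/C=C(C)/CCC=C(C)C | intermediate
8 | 2,4‑dimethyl‑3‑[(3E,7E,11E)‑3,8,12,16‑tetramethylheptadeca‑3,7,11,15‑tetraen‑1‑yl]phenol | Cc1ccc(O)c(C)c1CC/C(C)=C/CC/C=C(C)/CC/C=C(C)/CCC=C(C)C | intermediate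
9 | (4aR,5R,6R)‑dienone (8α‑hydroxy‑1,4‑dien‑3‑one) | CC(C)=CCC/C(C)=C/CC/C(C)=C/CC[C@@H]1[C@@]2(C)C=CC(=O)C(C)=C2CC[C@@]1(C)O | intermediate
10 | (4aR,5R,6R)‑enone (8α‑hydroxy‑4‑en‑3‑one) | CC(C)=CCC/C(C)=C/CC/C(C)=C/CC[C@@H]1[C@@]2(C)CCC(=O)C(C)=C2CC[C@@]1(C)O | intermediate
11 | (4aS,5R,6R,8aR)‑4,4‑dimethyl‑3‑ketone | CC(C)=CCC/C(C)=C/CC/C(C)=C/CC[C@@H]1[C@@]2(C)CCC(=O)C(C)(C)[C@@H]2CC[C@@]1(C)O | intermediate
12 | (3S,5R,8R,9R,10S)‑3β,8α‑diol (CID57401582) | CC(C)=CCC/C(C)=C/CC/C(C)=C/CC[C@@H]1[C@@]2(C)CC[C@H](O)C(C)(C)[C@@H]2CC[C@@]1(C)O | target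

## Summary

Total steps: 9. Longest linear sequence: 8 (3 → 4 → 5 → 7 → 8 → 9 → 10 → 11 → 12); the 1 → 2 branch is one step.

Steps most likely to fail, with fallbacks:

1. **Step 6.** Risks are attack at the ortho carbon C4 instead of para C10, capture of the C8 cation by the C13=C14 olefin (6‑6‑5 tricycle) or elimination instead of hydration, and modest ee.
   Fallback: replace the oxidative umpolung with a stereospecific alkylative dearomatization. Couple 2 with the 9‑BBN adduct of 4 to give the aryl‑prenyl allylic alcohol, fix C8/C9 by Sharpless epoxidation, and close ring B by phenoxide para‑C‑alkylation (6‑endo opening at C9). After the ring‑A steps, attach the farnesyl unit at C11 through a phenyl sulfone (alkylation with farnesyl bromide, reductive desulfonylation).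

2. **Step 4.** Risks are α/γ scrambling or SN2′ on the dienyl chloride and Wurtz homocoupling.
   Fallback: switch from allylmetal coupling to Biellmann chemistry. Alkylate lithiated (E,E)‑farnesyl phenyl sulfone with the dienyl bromide, then remove the sulfone with Pd(dppp)/LiBHEt3.

3. **Step 5.** Risks are diene hydroboration selectivity and coupling at a di‑ortho‑substituted bromide bearing a free phenoxide.
   Fallback: build the C8=C9 olefin and the aryl bond differently. Make homofarnesal from 6, add isopropenylmagnesium bromide, run a Johnson orthoester Claisen to the (E)‑C22 ester, saponify, and join to the O‑silylated arylzinc from 2 by Ni‑catalysed decarboxylative (redox‑active ester) arylation.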